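**Strategy**

The oxane ring (O1; C2 with the arylethyl chain; C3 = CH2; C4 with the phloroglucinol aryl; C5 with the diarylheptenyl chain; C6 with 4-hydroxyphenyl) carries all four substituents equatorially, so it can be closed under thermodynamic control. A nitro group is lent to C3: it first makes C4 electrophilic for an organocatalytic Michael addition that sets C4 and C5, then makes C3 nucleophilic. The key step joins the resulting γ-nitroaldehyde with 3-arylpropanal in a domino Henry/hemiacetalisation that forms C2–C3 and O1–C6 in one operation and sets C2. The nitro group and the lactol oxidation level at C6 are removed afterwards.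

Key step: step 12

Remark: Ts = 4-methylbenzenesulfonyl, Piv = 2,2-dimethylpropanoyl; ring locants are those of the overview; lactol 19 is expected as an anomeric mixture, so C6 is left undefined in its SMILES.

**Route**

Step 1
Reactants: 1 methyl 3-(4-hydroxyphenyl)propanoate
Product: 2 methyl 3-[4-(tosyloxy)phenyl]propanoate
Conditions: TsCl, Et3N, DMAP (cat.), CH2Cl2, 0 °C → rt
Reagents that add atoms: 4-methylbenzenesulfonyl chloride, Cc1ccc(S(Cl)(=O)=O)cc1
Why: Sulfonylation of the phenol; the electron-poor aryl tosylate should keep the later benzylic positions from ionising and survive all acidic, radical and organometallic steps.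

Step 2
Reactants: 2 methyl 3-[4-(tosyloxy)phenyl]propanoate
Product: 3 3-[4-(tosyloxy)phenyl]propanal
Conditions: iBu2AlH (1.1 equiv), CH2Cl2, −78 °C; aq. KNaC4H4O6
Reagents that add atoms: none
Why: Partial ester reduction with iBu2AlH stops at the tetrahedral aluminium hemiacetal at −78 °C and should release the aldehyde on work-up.

Step 3
Reactants: 4 (E)-4-(4-hydroxyphenyl)but-3-en-2-one
Product: 5 (E)-4-[4-(tosyloxy)phenyl]but-3-en-2-one
Conditions: TsCl, Et3N, DMAP (cat.), CH2Cl2, 0 °C → rt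
Reagents that add atoms: 4-methylbenzenesulfonyl chloride, Cc1ccc(S(Cl)(=O)=O)cc1
Why: Phenol sulfonylation as in step 1.

Step 4
Reactants: 5 (E)-4-[4-(tosyloxy)phenyl]but-3-en-2-one; 3 3-[4-(tosyloxy)phenyl]propanal
Product: 8 (S,E)-5-hydroxy-1,7-bis[4-(tosyloxy)phenyl]hept-1-en-3-one, via silyl dienol ether 6 (not isolated), via O-silyl aldol 7 (not isolated)
Conditions: TMSOTf, Et3N, CH2Cl2, 0 °C; solvent exchange; then 3, (S)-N-tosyltryptophan-derived B-n-butyl-oxazaborolidinone (20 mol%), EtCN, −78 °C; 1 M HCl/THF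
Reagents that add atoms: none
Why: Soft enolisation followed by a catalytic asymmetric Mukaiyama aldol reaction, in which the oxazaborolidinone should shield one aldehyde face so that Re-face attack sets the (S) carbinol; any minor enantiomer becomes a separable diastereomer after step 6.

Step 5
Reactants: 8 (S,E)-5-hydroxy-1,7-bis[4-(tosyloxy)phenyl]hept-1-en-3-one
Product: 9 (S,E)-3-oxo-1,7-bis[4-(tosyloxy)phenyl]hept-1-en-5-yl pivalate
Conditions: PivCl, pyridine, DMAP (cat.), CH2Cl2, 0 °C → rt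
Reagents that add atoms: pivaloyl chloride, CC(C)(C)C(Cl)=O
Why: DMAP-catalysed acylation of the secondary alcohol; pivalate is a poor leaving group, so E1cB elimination of the β-acyloxy ketone should not compete under these mild conditions.

Step 6
Reactants: 9 (S,E)-3-oxo-1,7-bis[4-(tosyloxy)phenyl]hept-1-en-5-yl pivalate
Product: 10 (3R,5S,E)-3-hydroxy-1,7-bis[4-(tosyloxy)phenyl]hept-1-en-5-yl pivalate
Conditions: (S)-2-methyl-CBS-oxazaborolidine (20 mol%), catecholborane, toluene, −78 °C; aq. NaOH work-up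
Reagents that add atoms: none
Why: Corey–Bakshi–Shibata reduction; reagent-controlled 1,2-hydride delivery to the enone (alkenyl as the large group) should set the (3R) allylic carbinol, anti to the C5 pivalate.

Step 7
Reactants: 10 (3R,5S,E)-3-hydroxy-1,7-bis[4-(tosyloxy)phenyl]hept-1-en-5-yl pivalate
Product: 12 (3R,4E,7S)-1-oxo-3,9-bis[4-(tosyloxy)phenyl]non-4-en-7-yl pivalate, via allyl vinyl ether 11 (not isolated)
Conditions: ethyl vinyl ether (solvent), Hg(OAc)2 (cat.), reflux; concentrate; toluene, sealed tube, 130 °C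
Reagents that add atoms: ethyl vinyl ether, C=COCC
Why: Transvinylation then Claisen rearrangement through a chair transition state with the carbinol substituent equatorial, which should transfer the C3 chirality suprafacially to the new benzylic centre (3R in 12) and give the E-alkene.

Step 8
Reactants: 13 2,4,6-trimethoxybenzaldehyde
Product: 14 2,6-dihydroxy-4-methoxybenzaldehyde
Conditions: BBr3 (2.2 equiv), CH2Cl2, −78 → 0 °C; H2O
Reagents that add atoms: none
Why: Chelation-directed ether cleavage; boron bound to the formyl oxygen should cleave the two ortho methoxy groups faster than the para one.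

Step 9
Reactants: 14 2,6-dihydroxy-4-methoxybenzaldehyde
Product: 15 2-formyl-5-methoxy-1,3-phenylene bis(pivalate)
Conditions: PivCl (2.5 equiv), Et3N, DMAP (cat.), CH2Cl2, 0 °C → rt
Reagents that add atoms: pivaloyl chloride, CC(C)(C)C(Cl)=O
Why: Acylation of both phenols; the ester groups make the later nitroalkene more electrophilic and can be removed without touching aryl tosylates.

Step 10
Reactants: 15 2-formyl-5-methoxy-1,3-phenylene bis(pivalate)
Product: 16 5-methoxy-2-[(E)-2-nitroethenyl]-1,3-phenylene bis(pivalate)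
Conditions: MeNO2, NH4OAc, AcOH, 90 °C
Reagents that add atoms: nitromethane, C[N+](=O)[O-]
Why: Henry condensation (nitroaldol addition then dehydration) should give the thermodynamically favoured E-nitroalkene.

Step 11
Reactants: 12 (3R,4E,7S)-1-oxo-3,9-bis[4-(tosyloxy)phenyl]non-4-en-7-yl pivalate; 16 5-methoxy-2-[(E)-2-nitroethenyl]-1,3-phenylene bis(pivalate)
Product: 17 (2S,3R)-3-[4-methoxy-2,6-bis(pivaloyloxy)phenyl]-4-nitro-2-[(1S,2E,5S)-5-(pivaloyloxy)-1,7-bis(4-tosyloxyphenyl)hept-2-en-1-yl]butanal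
Conditions: (R)-α,α-diphenylprolinol trimethylsilyl ether (20 mol%), 4-nitrophenol (20 mol%), toluene, 0 °C → rt
Reagents that add atoms: none
Why: Enamine-catalysed Michael addition of an aldehyde to a nitroalkene; the E-enamine of the (R)-catalyst should add through the acyclic synclinal transition state to give the syn (2S,3R) adduct, which fixes C5 and C4 of the ring under catalyst control.

Step 12
Reactants: 17 the γ-nitroaldehyde of step 11; 3 3-[4-(tosyloxy)phenyl]propanal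
Product: 19 all-equatorial lactol 3-nitro-4-[4-methoxy-2,6-bis(pivaloyloxy)phenyl]-5-[(1S,2E,5S)-5-(pivaloyloxy)-1,7-bis(4-tosyloxyphenyl)hept-2-en-1-yl]-2-[2-(4-tosyloxyphenyl)ethyl]oxan-6-ol, via open-chain nitro aldol 18 (not isolated)
Conditions: 3 (1.5 equiv), Et3N (1.0 equiv), THF, 0 °C → rt, until the lactol mixture has converged
Reagents that add atoms: none
Why: Et3N generates the nitronate at C3 of 17, which adds to the unhindered aldehyde 3 (Henry reaction, C2–C3), and the β-nitro alcohol 18 closes onto the C6 formyl group (hemiacetalisation, O1–C6). The closest known reaction type is the domino Henry/hemiacetalisation of γ-nitroaldehydes with a second aldehyde, which gives tetrahydropyranols after organocatalytic Michael additions. The oxane ring closes by 6-exo-trig attack of the C2 hydroxyl on the aldehyde carbon. C2 is set under thermodynamic control: the Henry step is reversible and C3 is epimerisable through its nitronate, so the system should drain into the chair with the C2 chain, C3 nitro, C4 aryl and C5 chain all equatorial, anchored by C4 and C5 from step 11, while C3 and C6 are transient centres erased in steps 13 and 14. The selectivity needed is cross- over self-condensation and all-equatorial convergence; the excess of linear aldehyde 3 over the α-branched formyl group of 17 and the lactol as thermodynamic sink should secure it.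

Step 13
Reactants: 19 the lactol of step 12
Product: 20 3-nitro δ-lactone (oxan-6-one with the C2–C5 substituents of 19 all equatorial)
Conditions: Dess–Martin periodinane, CH2Cl2, 0 °C → rt
Reagents that add atoms: none
Why: Dess–Martin oxidation of the lactol under non-basic conditions, which should avoid retro-Henry opening and elimination of the β-nitro ester.

Step 14
Reactants: 20 the 3-nitro δ-lactone
Product: 21 δ-lactone with C3 = CH2 (C2 chain, C4 aryl and C5 chain equatorial)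
Conditions: Bu3SnH (5 equiv), AIBN (portions), toluene, 110 °C
Reagents that add atoms: none
Why: Radical denitration; the stannyl radical adds to the nitro group, the secondary C3 radical is released and reduced by Bu3SnH, as known for ring nitro groups of nitro sugars, and no stereocentre remains at C3.

Step 15
Reactants: 22 4-iodophenol
Product: 23 4-iodophenyl 4-methylbenzenesulfonate
Conditions: TsCl, Et3N, DMAP (cat.), CH2Cl2, 0 °C → rt
Reagents that add atoms: 4-methylbenzenesulfonyl chloride, Cc1ccc(S(Cl)(=O)=O)cc1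
Why: Phenol sulfonylation as in step 1.

Step 16
Reactants: 21 the denitrated δ-lactone; 23 4-iodophenyl 4-methylbenzenesulfonate
Product: 26 all-equatorial oxane 4-[4-methoxy-2,6-bis(pivaloyloxy)phenyl]-5-[(1S,2E,5S)-5-(pivaloyloxy)-1,7-bis(4-tosyloxyphenyl)hept-2-en-1-yl]-6-(4-tosyloxyphenyl)-2-[2-(4-tosyloxyphenyl)ethyl]oxane, via aryl Grignard reagent 24 (not isolated), via aryl hemiketal 25 (not isolated)
Conditions: 23, iPrMgCl·LiCl, THF, −20 °C; then 21, −78 → −40 °C; aq. NH4Cl; crude: Et3SiH, BF3·OEt2, CH2Cl2/MeCN, −40 °C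
Reagents that add atoms: none
Why: Iodine–magnesium exchange and single Grignard addition to the lactone, then ionisation of the hemiketal to the 6-aryl oxocarbenium ion and axial hydride delivery from Et3SiH (as in C-aryl glycoside synthesis), which should place the aryl group equatorial and cis to the C2 chain.

Step 17
Reactants: 26 the tris-pivalate oxane
Product: 27 triol with free 2,6-dihydroxy-4-methoxyphenyl group and free side-chain carbinol (three aryl tosylates kept)
Conditions: iBu2AlH (8 equiv), CH2Cl2, −78 °C; aq. KNaC4H4O6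
Reagents that add atoms: none
Why: Reductive cleavage of the three pivalates by excess iBu2AlH, which should leave the aryl sulfonates, the alkene and the oxane untouched.

Step 18
Reactants: 27 the triol
Product: 29 methyl ketone (3-acetyl-2,6-dihydroxy-4-methoxyphenyl group at C4), via ketiminium chloride 28 (not isolated)
Conditions: MeCN, ZnCl2, HCl (g), Et2O, 0 °C; then H2O, 60 °C
Reagents that add atoms: acetonitrile, CC#N; water, O
Why: Hoesch acylation; the nitrilium electrophile should attack only the resorcinol-type ring, ortho to a free hydroxyl at one of two equivalent positions, and hydrolysis of the ketiminium salt gives the acetophenone (any imidate-derived O-acetate is cleaved in step 19).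

Step 19
Reactants: 29 the methyl ketone; 30 4-hydroxybenzaldehyde
Product: 32 target, via pentaphenol ketone 31 (not isolated)
Conditions: KOH, H2O/1,4-dioxane, 80 °C, Ar; cool; 30 (excess), 50% aq. KOH, EtOH, rt; acidify to pH 4–5
Reagents that add atoms: none
Why: Hydroxide cleaves the aryl sulfonates at sulfur (no methoxide, so no methyl tosylate that could O-methylate), then Claisen–Schmidt condensation with 30 and E1cB dehydration should give the E-chalcone.

**Compound list**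

1 | methyl 3-(4-hydroxyphenyl)propanoate | COC(=O)CCc1ccc(O)cc1 | starting material
2 | methyl 3-[4-(tosyloxy)phenyl]propanoate | COC(=O)CCc1ccc(OS(=O)(=O)c2ccc(C)cc2)cc1 | intermediate
3 | 3-[4-(tosyloxy)phenyl]propanal | O=CCCc1ccc(OS(=O)(=O)c2ccc(C)cc2)cc1 | intermediate
4 | (E)-4-(4-hydroxyphenyl)but-3-en-2-one | CC(=O)/C=C/c1ccc(O)cc1 | starting material
5 | (E)-4-[4-(tosyloxy)phenyl]but-3-en-2-one | CC(=O)/C=C/c1ccc(OS(=O)(=O)c2ccc(C)cc2)cc1 | intermediate
6 | (E)-4-[4-(tosyloxy)phenyl]-2-(trimethylsilyloxy)buta-1,3-diene | C=C(O[Si](C)(C)C)/C=C/c1ccc(OS(=O)(=O)c2ccc(C)cc2)cc1 | intermediate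
7 | (S,E)-1,7-bis[4-(tosyloxy)phenyl]-5-(trimethylsilyloxy)hept-1-en-3-one | O=C(/C=C/c1ccc(OS(=O)(=O)c2ccc(C)cc2)cc1)C[C@@H](O[Si](C)(C)C)CCc1ccc(OS(=O)(=O)c2ccc(C)cc2)cc1 | intermediate
8 | (S,E)-5-hydroxy-1,7-bis[4-(tosyloxy)phenyl]hept-1-en-3-one | O=C(/C=C/c1ccc(OS(=O)(=O)c2ccc(C)cc2)cc1)C[C@@H](O)CCc1ccc(OS(=O)(=O)c2ccc(C)cc2)cc1 | intermediate
9 | (S,E)-3-oxo-1,7-bis[4-(tosyloxy)phenyl]hept-1-en-5-yl pivalate | O=C(/C=C/c1ccc(OS(=O)(=O)c2ccc(C)cc2)cc1)C[C@@H](OC(=O)C(C)(C)C)CCc1ccc(OS(=O)(=O)c2ccc(C)cc2)cc1 | intermediate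
10 | (3R,5S,E)-3-hydroxy-1,7-bis[4-(tosyloxy)phenyl]hept-1-en-5-yl pivalate | O[C@@H](/C=C/c1ccc(OS(=O)(=O)c2ccc(C)cc2)cc1)C[C@@H](OC(=O)C(C)(C)C)CCc1ccc(OS(=O)(=O)c2ccc(C)cc2)cc1 | intermediate
11 | vinyl ether of 10 | C=CO[C@@H](/C=C/c1ccc(OS(=O)(=O)c2ccc(C)cc2)cc1)C[C@@H](OC(=O)C(C)(C)C)CCc1ccc(OS(=O)(=O)c2ccc(C)cc2)cc1 | intermediate
12 | (3R,4E,7S)-1-oxo-3,9-bis[4-(tosyloxy)phenyl]non-4-en-7-yl pivalate | O=CC[C@H](/C=C/C[C@@H](OC(=O)C(C)(C)C)CCc1ccc(OS(=O)(=O)c2ccc(C)cc2)cc1)c1ccc(OS(=O)(=O)c2ccc(C)cc2)cc1 | intermediate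
13 | 2,4,6-trimethoxybenzaldehyde | COc1cc(OC)c(C=O)c(OC)c1 | starting material
14 | 2,6-dihydroxy-4-methoxybenzaldehyde | COc1cc(O)c(C=O)c(O)c1 | intermediate
15 | 2-formyl-5-methoxy-1,3-phenylene bis(pivalate) | COc1cc(OC(=O)C(C)(C)C)c(C=O)c(OC(=O)C(C)(C)C)c1 | intermediate
16 | 5-methoxy-2-[(E)-2-nitroethenyl]-1,3-phenylene bis(pivalate) | COc1cc(OC(=O)C(C)(C)C)c(/C=C/[N+](=O)[O-])c(OC(=O)C(C)(C)C)c1 | intermediate
17 | (2S,3R)-γ-nitroaldehyde (syn Michael adduct of 12 and 16) | COc1cc(OC(=O)C(C)(C)C)c([C@H](C[N+](=O)[O-])[C@@H](C=O)[C@H](/C=C/C[C@@H](OC(=O)C(C)(C)C)CCc2ccc(OS(=O)(=O)c3ccc(C)cc3)cc2)c2ccc(OS(=O)(=O)c3ccc(C)cc3)cc2)c(OC(=O)C(C)(C)C)c1 | intermediate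
18 | open-chain nitro aldol of 17 and 3 | COc1cc(OC(=O)C(C)(C)C)c([C@H]([C@@H]([N+](=O)[O-])[C@@H](O)CCc2ccc(OS(=O)(=O)c3ccc(C)cc3)cc2)[C@@H](C=O)[C@H](/C=C/C[C@@H](OC(=O)C(C)(C)C)CCc2ccc(OS(=O)(=O)c3ccc(C)cc3)cc2)c2ccc(OS(=O)(=O)c3ccc(C)cc3)cc2)c(OC(=O)C(C)(C)C)c1 | intermediate
19 | all-equatorial 3-nitro lactol (anomeric mixture) | COc1cc(OC(=O)C(C)(C)C)c([C@@H]2[C@@H]([N+](=O)[O-])[C@H](CCc3ccc(OS(=O)(=O)c4ccc(C)cc4)cc3)OC(O)[C@H]2[C@H](/C=C/C[C@@H](OC(=O)C(C)(C)C)CCc2ccc(OS(=O)(=O)c3ccc(C)cc3)cc2)c2ccc(OS(=O)(=O)c3ccc(C)cc3)cc2)c(OC(=O)C(C)(C)C)c1 | intermediate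
20 | 3-nitro δ-lactone | COc1cc(OC(=O)C(C)(C)C)c([C@@H]2[C@@H]([N+](=O)[O-])[C@H](CCc3ccc(OS(=O)(=O)c4ccc(C)cc4)cc3)OC(=O)[C@H]2[C@H](/C=C/C[C@@H](OC(=O)C(C)(C)C)CCc2ccc(OS(=O)(=O)c3ccc(C)cc3)cc2)c2ccc(OS(=O)(=O)c3ccc(C)cc3)cc2)c(OC(=O)C(C)(C)C)c1 | intermediate
21 | denitrated δ-lactone | COc1cc(OC(=O)C(C)(C)C)c([C@@H]2C[C@H](CCc3ccc(OS(=O)(=O)c4ccc(C)cc4)cc3)OC(=O)[C@H]2[C@H](/C=C/C[C@@H](OC(=O)C(C)(C)C)CCc2ccc(OS(=O)(=O)c3ccc(C)cc3)cc2)c2ccc(OS(=O)(=O)c3ccc(C)cc3)cc2)c(OC(=O)C(C)(C)C)c1 | intermediate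
22 | 4-iodophenol | Oc1ccc(I)cc1 | starting material
23 | 4-iodophenyl 4-methylbenzenesulfonate | Cc1ccc(S(=O)(=O)Oc2ccc(I)cc2)cc1 | intermediate
24 | 4-(tosyloxy)phenylmagnesium chloride–lithium chloride | Cc1ccc(S(=O)(=O)Oc2ccc([Mg]Cl)cc2)cc1.[Li+].[Cl-] | intermediate
25 | C6 aryl hemiketal (OH axial, aryl equatorial) | COc1cc(OC(=O)C(C)(C)C)c([C@@H]2C[C@H](CCc3ccc(OS(=O)(=O)c4ccc(C)cc4)cc3)O[C@](O)(c3ccc(OS(=O)(=O)c4ccc(C)cc4)cc3)[C@H]2[C@H](/C=C/C[C@@H](OC(=O)C(C)(C)C)CCc2ccc(OS(=O)(=O)c3ccc(C)cc3)cc2)c2ccc(OS(=O)(=O)c3ccc(C)cc3)cc2)c(OC(=O)C(C)(C)C)c1 | intermediate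
26 | all-equatorial oxane, tris-pivalate tetra-tosylate | COc1cc(OC(=O)C(C)(C)C)c([C@@H]2C[C@H](CCc3ccc(OS(=O)(=O)c4ccc(C)cc4)cc3)O[C@H](c3ccc(OS(=O)(=O)c4ccc(C)cc4)cc3)[C@H]2[C@H](/C=C/C[C@@H](OC(=O)C(C)(C)C)CCc2ccc(OS(=O)(=O)c3ccc(C)cc3)cc2)c2ccc(OS(=O)(=O)c3ccc(C)cc3)cc2)c(OC(=O)C(C)(C)C)c1 | intermediate
27 | triol (free resorcinol ring and side-chain carbinol) | COc1cc(O)c([C@@H]2C[C@H](CCc3ccc(OS(=O)(=O)c4ccc(C)cc4)cc3)O[C@H](c3ccc(OS(=O)(=O)c4ccc(C)cc4)cc3)[C@H]2[C@H](/C=C/C[C@@H](O)CCc2ccc(OS(=O)(=O)c3ccc(C)cc3)cc2)c2ccc(OS(=O)(=O)c3ccc(C)cc3)cc2)c(O)c1 | intermediate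
28 | ketiminium chloride of 29 | COc1cc(O)c([C@@H]2C[C@H](CCc3ccc(OS(=O)(=O)c4ccc(C)cc4)cc3)O[C@H](c3ccc(OS(=O)(=O)c4ccc(C)cc4)cc3)[C@H]2[C@H](/C=C/C[C@@H](O)CCc2ccc(OS(=O)(=O)c3ccc(C)cc3)cc2)c2ccc(OS(=O)(=O)c3ccc(C)cc3)cc2)c(O)c1C(C)=[NH2+].[Cl-] | intermediate
29 | methyl ketone, tris-tosylate | COc1cc(O)c([C@@H]2C[C@H](CCc3ccc(OS(=O)(=O)c4ccc(C)cc4)cc3)O[C@H](c3ccc(OS(=O)(=O)c4ccc(C)cc4)cc3)[C@H]2[C@H](/C=C/C[C@@H](O)CCc2ccc(OS(=O)(=O)c3ccc(C)cc3)cc2)c2ccc(OS(=O)(=O)c3ccc(C)cc3)cc2)c(O)c1C(C)=O | intermediate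
30 | 4-hydroxybenzaldehyde | O=Cc1ccc(O)cc1 | starting material
31 | pentaphenol methyl ketone | COc1cc(O)c([C@@H]2C[C@H](CCc3ccc(O)cc3)O[C@H](c3ccc(O)cc3)[C@H]2[C@H](/C=C/C[C@@H](O)CCc2ccc(O)cc2)c2ccc(O)cc2)c(O)c1C(C)=O | intermediate
32 | target (ring C2 S, C4 R, C5 R, C6 S in the locants used here; side chain 1S,5S) | COc1cc(O)c([C@@H]2C[C@H](CCc3ccc(O)cc3)O[C@H](c3ccc(O)cc3)[C@H]2[C@H](/C=C/C[C@@H](O)CCc2ccc(O)cc2)c2ccc(O)cc2)c(O)c1C(=O)/C=C/c1ccc(O)cc1 | target

**Step count and risks**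

Total steps: 19. Longest linear sequence: 14 (steps 1, 2, 4, 5, 6, 7, 11, 12, 13, 14, 16, 17, 18, 19).

Step 11 may fail through slow enamine addition to the doubly ortho-substituted nitroalkene and through mismatched double stereodifferentiation with the adjacent benzylic centre, which would erode conversion and diastereoselectivity.

Step 12 may fail through incomplete equilibration (retro-Henry exchange too slow for all-equatorial convergence), dehydration of the nitro aldol, or self-aldolisation of 3. The fallback sets out from 17 and comes back at 20. Pinnick oxidation (NaClO2, NaH2PO4, 2-methylbut-2-ene) gives the γ-nitro acid F1, and Me3SiCHN2 gives its methyl ester F2. Henry addition of F2 to 3 (1,1,3,3-tetramethylguanidine, THF) is then followed in the same operation by irreversible lactonisation of the nitro alkoxide onto the ester. C2–C3 and O1–C6 therefore still form together, the reversible Henry step feeds the fastest-closing all-equatorial diastereomer, and lactone 20 is reached without a lactol oxidation.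

Step 19 may fail through a sluggish aldol condensation between the polyphenolate ketone and the phenolate aldehyde, with air oxidation or retro-aldol cleavage over the long reaction time. The fallback sets out from 27 and comes back at 32. Commercial p-coumaric acid is tosylated to (E)-3-[4-(tosyloxy)phenyl]acrylic acid F3. Friedel–Crafts C-acylation of 27 with F3, activated as its mixed trifluoroacetic anhydride (TFAA, CH2Cl2, then BF3·OEt2), installs the whole cinnamoyl unit ortho to a phenol and gives the tetra-tosyl chalcone F4. Any flavanone or O-acyl by-products reopen or hydrolyse in base. Aqueous KOH in dioxane then removes the four tosylates to give 32.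

**Further compounds**

F1 | step 12 | γ-nitro acid from 17 | COc1cc(OC(=O)C(C)(C)C)c([C@H](C[N+](=O)[O-])[C@@H](C(=O)O)[C@H](/C=C/C[C@@H](OC(=O)C(C)(C)C)CCc2ccc(OS(=O)(=O)c3ccc(C)cc3)cc2)c2ccc(OS(=O)(=O)c3ccc(C)cc3)cc2)c(OC(=O)C(C)(C)C)c1
F2 | step 12 | methyl ester of F1 | COc1cc(OC(=O)C(C)(C)C)c([C@H](C[N+](=O)[O-])[C@@H](C(=O)OC)[C@H](/C=C/C[C@@H](OC(=O)C(C)(C)C)CCc2ccc(OS(=O)(=O)c3ccc(C)cc3)cc2)c2ccc(OS(=O)(=O)c3ccc(C)cc3)cc2)c(OC(=O)C(C)(C)C)c1
F3 | step 19 | (E)-3-[4-(tosyloxy)phenyl]acrylic acid | OC(=O)/C=C/c1ccc(OS(=O)(=O)c2ccc(C)cc2)cc1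
F4 | step 19 | tetra-tosyl chalcone | COc1cc(O)c([C@@H]2C[C@H](CCc3ccc(OS(=O)(=O)c4ccc(C)cc4)cc3)O[C@H](c3ccc(OS(=O)(=O)c4ccc(C)cc4)cc3)[C@H]2[C@H](/C=C/C[C@@H](O)CCc2ccc(OS(=O)(=O)c3ccc(C)cc3)cc2)c2ccc(OS(=O)(=O)c3ccc(C)cc3)cc2)c(O)c1C(=O)/C=C/c1ccc(OS(=O)(=O)c2ccc(C)cc2)cc1
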